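**Retrosynthetic overview**
- The target comes from its pentakis-MOM ether by one mild acid solvolysis at the end.
- Key disconnection: the bond between the ketone β-CH2 and ring B. The β-carbon is delivered as a ketone homoenolate, masked as a 1-arylcyclopropanol on ring A, and joined to a ring B aryl bromide by palladium-catalysed ring-opening cross-coupling.
- The ring A cyclopropanol comes from phloroglucinol tris-MOM ether by two successive ortho-lithiations: the first trapped with prenyl bromide, the second with cyclopropanone released from its ethyl hemiacetal.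
- The ring B bromide comes from 3,5-dibromosalicylaldehyde by Dakin oxidation, MOM protection, then ortho-selective Br/Mg exchange and prenylation.
- Both benzene rings are bought. The only ring built is the cyclopropane (step 3), and it is opened again in the key step (step 7).

Assumption: the target has no stereocentre and no stereogenic double bond, so it is achiral and the route makes that one compound; the cyclopropanone ethyl hemiacetal used in step 3 is taken as a catalogue compound.

**Route**

Step 1
Reactants: 1 phloroglucinol (benzene-1,3,5-triol)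
Product: 2 1,3,5-tris(methoxymethoxy)benzene
Conditions: NaH (3.6 equiv), MOMCl (3.6 equiv), DMF, 0 °C → rt
Reagents that add atoms: chloromethyl methyl ether, COCCl
Why: Williamson-type O-alkylation of the three phenoxides (MOM protection); the hard chloromethyl ether alkylates oxygen rather than carbon, and the OMOM groups later direct both lithiations.

Step 2
Reactants: 2 1,3,5-tris(methoxymethoxy)benzene; 3 prenyl bromide (1-bromo-3-methylbut-2-ene)
Product: 5 1,3,5-tris(methoxymethoxy)-2-(3-methylbut-2-en-1-yl)benzene, via aryllithium 4 (not isolated)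
Conditions: n-BuLi (1.05 equiv), THF, 0 °C, 1 h; then 3, –78 °C → rt
Reagents that add atoms: none
Why: Directed ortho-metalation between two OMOM groups (all three sites equivalent) gives 4, and SN2 alkylation at the primary allylic carbon of 3 gives the linear prenyl arene; no stereocentre is formed.

Step 3
Reactants: 5 1,3,5-tris(methoxymethoxy)-2-(3-methylbut-2-en-1-yl)benzene; 6 1-ethoxycyclopropan-1-ol
Product: 10 1-[2,4,6-tris(methoxymethoxy)-3-(3-methylbut-2-en-1-yl)phenyl]cyclopropan-1-ol, via aryllithium 7 (not isolated), via magnesium hemiacetalate 8 (not isolated), via cyclopropanone 9 (not isolated)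
Conditions: 5, n-BuLi (1.1 equiv), THF, 0 °C, 1 h; then 8 (1.5 equiv, made apart from 6 and MeMgBr, THF, 0 °C), –78 → 40 °C; H2O
Reagents that add atoms: none
Why: A second directed ortho-metalation at one of the two equivalent positions between two OMOM groups gives 7, which undergoes 1,2-addition to the strained, highly electrophilic cyclopropanone 9 released from hemiacetalate 8 by loss of EtOMgBr; no stereocentre is formed.

Step 4
Reactants: 11 3,5-dibromosalicylaldehyde (3,5-dibromo-2-hydroxybenzaldehyde)
Product: 13 3,5-dibromobenzene-1,2-diol, via aryl formate 12 (not isolated)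
Conditions: H2O2 (30% aq, 1.2 equiv), NaOH (1.0 equiv), THF/H2O, 0 °C → rt
Reagents that add atoms: hydrogen peroxide, OO
Why: Dakin oxidation: the ortho-phenoxide drives aryl migration in the hydroperoxide adduct to give formate 12, which is saponified in the flask; the electron-poor dibromocatechol resists over-oxidation.

Step 5
Reactants: 13 3,5-dibromobenzene-1,2-diol
Product: 14 1,5-dibromo-2,3-bis(methoxymethoxy)benzene
Conditions: NaH (2.4 equiv), MOMCl (2.4 equiv), DMF, 0 °C → rt
Reagents that add atoms: chloromethyl methyl ether, COCCl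
Why: Williamson-type O-alkylation (MOM protection) of both catechol oxygens; the aryl bromides are inert and the new OMOM group will direct the next step.

Step 6
Reactants: 14 1,5-dibromo-2,3-bis(methoxymethoxy)benzene; 3 prenyl bromide
Product: 16 5-bromo-1,2-bis(methoxymethoxy)-3-(3-methylbut-2-en-1-yl)benzene, via arylmagnesium chloride 15 (not isolated)
Conditions: iPrMgCl·LiCl (1.05 equiv), THF, –10 °C → rt; then CuBr·SMe2 (5 mol%), 3, –20 °C → rt
Reagents that add atoms: none
Why: Knochel halogen–magnesium exchange is directed to the bromine ortho to the chelating OMOM group, and copper-catalysed SN2 allylation of 15 by 3 gives the linear prenyl arene while the remote bromine para to that OMOM group is kept for the coupling.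

Step 7
Reactants: 10 1-[2,4,6-tris(methoxymethoxy)-3-(3-methylbut-2-en-1-yl)phenyl]cyclopropan-1-ol; 16 5-bromo-1,2-bis(methoxymethoxy)-3-(3-methylbut-2-en-1-yl)benzene
Product: 17 3-[3,4-bis(methoxymethoxy)-5-(3-methylbut-2-en-1-yl)phenyl]-1-[2,4,6-tris(methoxymethoxy)-3-(3-methylbut-2-en-1-yl)phenyl]propan-1-one
Conditions: Pd(OAc)2 (5 mol%), XPhos (10 mol%), Cs2CO3 (2 equiv), toluene, 80 °C, argon
Reagents that add atoms: none
Why: Palladium-catalysed ring-opening arylation of a cyclopropanol (ketone homoenolate cross-coupling): zerovalent palladium inserts into the unhindered C–Br bond of 16, the cyclopropanol binds as a divalent arylpalladium alkoxide, strain-driven β-carbon elimination gives the β-palladated ketone so the normally electrophilic β-carbon acts as the nucleophile, and the bulky biaryl phosphine makes reductive elimination outrun β-hydride elimination; no stereocentre is formed.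

Step 8
Reactants: 17 pentakis-MOM dihydrochalcone (name as in step 7)
Product: 18 3-[3,4-dihydroxy-5-(3-methylbut-2-en-1-yl)phenyl]-1-[2,4,6-trihydroxy-3-(3-methylbut-2-en-1-yl)phenyl]propan-1-one (2',4',6',3,4-pentahydroxy-3',5-diprenyldihydrochalcone)
Conditions: HCl (1.25 M in MeOH), 0 °C → rt, argon, stopped at full conversion
Reagents that add atoms: none
Why: Acid-catalysed acetal solvolysis (transacetalisation to methanol) removes all five MOM ethers; dilute acid at room temperature is milder than what is normally needed to cyclise an ortho-prenylphenol to a chroman, and a dihydrochalcone cannot close to a flavanone.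

**Compound list**
1 | phloroglucinol (benzene-1,3,5-triol) | Oc1cc(O)cc(O)c1 | starting material
2 | 1,3,5-tris(methoxymethoxy)benzene | COCOc1cc(OCOC)cc(OCOC)c1 | intermediate
3 | prenyl bromide (1-bromo-3-methylbut-2-ene) | CC(C)=CCBr | starting material
4 | [2,4,6-tris(methoxymethoxy)phenyl]lithium | [Li]c1c(OCOC)cc(OCOC)cc1OCOC | intermediate
5 | 1,3,5-tris(methoxymethoxy)-2-(3-methylbut-2-en-1-yl)benzene | CC(C)=CCc1c(OCOC)cc(OCOC)cc1OCOC | intermediate
6 | 1-ethoxycyclopropan-1-ol (cyclopropanone ethyl hemiacetal) | CCOC1(O)CC1 | starting material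
7 | [2,4,6-tris(methoxymethoxy)-3-(3-methylbut-2-en-1-yl)phenyl]lithium | [Li]c1c(OCOC)cc(OCOC)c(CC=C(C)C)c1OCOC | intermediate
8 | bromomagnesium 1-ethoxycyclopropan-1-olate | CCOC1(O[Mg]Br)CC1 | intermediate
9 | cyclopropanone | O=C1CC1 | intermediate
10 | 1-[2,4,6-tris(methoxymethoxy)-3-(3-methylbut-2-en-1-yl)phenyl]cyclopropan-1-ol | OC1(CC1)c1c(OCOC)cc(OCOC)c(CC=C(C)C)c1OCOC | intermediate
11 | 3,5-dibromosalicylaldehyde (3,5-dibromo-2-hydroxybenzaldehyde) | O=Cc1cc(Br)cc(Br)c1O | starting material
12 | 3,5-dibromo-2-hydroxyphenyl formate | O=COc1cc(Br)cc(Br)c1O | intermediate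
13 | 3,5-dibromobenzene-1,2-diol | Oc1cc(Br)cc(Br)c1O | intermediate
14 | 1,5-dibromo-2,3-bis(methoxymethoxy)benzene | COCOc1cc(Br)cc(Br)c1OCOC | intermediate
15 | [5-bromo-2,3-bis(methoxymethoxy)phenyl]magnesium chloride (LiCl complex) | COCOc1cc(Br)cc([Mg]Cl)c1OCOC | intermediate
16 | 5-bromo-1,2-bis(methoxymethoxy)-3-(3-methylbut-2-en-1-yl)benzene | COCOc1cc(Br)cc(CC=C(C)C)c1OCOC | intermediate
17 | 3-[3,4-bis(methoxymethoxy)-5-(3-methylbut-2-en-1-yl)phenyl]-1-[2,4,6-tris(methoxymethoxy)-3-(3-methylbut-2-en-1-yl)phenyl]propan-1-one | CC(C)=CCc1cc(CCC(=O)c2c(OCOC)cc(OCOC)c(CC=C(C)C)c2OCOC)cc(OCOC)c1OCOC | intermediate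
18 | 3-[3,4-dihydroxy-5-(3-methylbut-2-en-1-yl)phenyl]-1-[2,4,6-trihydroxy-3-(3-methylbut-2-en-1-yl)phenyl]propan-1-one | CC(C)=CCc1cc(CCC(=O)c2c(O)cc(O)c(CC=C(C)C)c2O)cc(O)c1O | target

**Step count**
Total: 8 steps. Longest linear sequence: 5 steps (steps 1, 2, 3, 7, 8; the other branch, steps 4, 5, 6, 7, 8, is equally long).

**Steps most likely to fail, with fallbacks**

Step 7 (key coupling). The carbinol carbon of 10 sits between two OMOM groups, so binding to palladium and β-carbon elimination may be slow. Base-induced opening of 10 to the ethyl ketone, or β-hydride elimination to the enone, could then win. The fallback sets out from 10 and 16 and comes back at 17. Cyclopropanol 10 is opened oxidatively (Pd(OAc)2 10 mol%, pyridine, O2 1 atm, toluene, 80 °C; ring-opening then β-hydride elimination) to the aryl vinyl ketone 1-[2,4,6-tris(methoxymethoxy)-3-(3-methylbut-2-en-1-yl)phenyl]prop-2-en-1-one F1. Bromide 16 is converted by Miyaura borylation (B2pin2, Pd(dppf)Cl2, KOAc, dioxane, 80 °C) into 2-[3,4-bis(methoxymethoxy)-5-(3-methylbut-2-en-1-yl)phenyl]-4,4,5,5-tetramethyl-1,3,2-dioxaborolane F2. Hayashi–Miyaura conjugate addition of F2 to F1 ([Rh(cod)OH]2 3 mol%, aq. KOH, dioxane, 50 °C) then gives 17.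

Step 3 (cyclopropanol formation). The doubly ortho-substituted aryllithium 7 may add poorly to cyclopropanone, or cyclopropanone may oligomerise before it is trapped. The fallback sets out from 5, through the same aryllithium 7, and comes back at 10. Aryllithium 7 is acylated with methyl chloroformate (THF, –78 °C) to methyl 2,4,6-tris(methoxymethoxy)-3-(3-methylbut-2-en-1-yl)benzoate F3. A Kulinkovich cyclopropanation of F3 (EtMgBr 3 equiv, Ti(OiPr)4 1 equiv, THF/Et2O, rt) builds the cyclopropanol on the ester carbon and gives 10, so no hindered aryl anion has to add to a ketone.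

Step 6 (exchange and prenylation). The Grignard 15 may attack prenyl bromide at the tertiary end (SN2', giving the 1,1-dimethylallyl isomer) or give homocoupling. The fallback sets out from 14, through 15, and comes back at 16. Grignard 15 is trapped with allyl bromide (CuBr·SMe2 5 mol%, THF, –20 °C → rt), where both ends are the same, to give 5-bromo-1,2-bis(methoxymethoxy)-3-(prop-2-en-1-yl)benzene F4. Cross-metathesis of F4 with 2-methylbut-2-ene (as co-solvent, second-generation Grubbs catalyst 3 mol%, CH2Cl2, 40 °C) converts the allyl group into prenyl and gives 16.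

**Further compounds**
F1 | step 7 | 1-[2,4,6-tris(methoxymethoxy)-3-(3-methylbut-2-en-1-yl)phenyl]prop-2-en-1-one | C=CC(=O)c1c(OCOC)cc(OCOC)c(CC=C(C)C)c1OCOC
F2 | step 7 | 2-[3,4-bis(methoxymethoxy)-5-(3-methylbut-2-en-1-yl)phenyl]-4,4,5,5-tetramethyl-1,3,2-dioxaborolane | COCOc1cc(B2OC(C)(C)C(C)(C)O2)cc(CC=C(C)C)c1OCOC
F3 | step 3 | methyl 2,4,6-tris(methoxymethoxy)-3-(3-methylbut-2-en-1-yl)benzoate | COC(=O)c1c(OCOC)cc(OCOC)c(CC=C(C)C)c1OCOC
F4 | step 6 | 5-bromo-1,2-bis(methoxymethoxy)-3-(prop-2-en-1-yl)benzene | COCOc1cc(Br)cc(CC=C)c1OCOC
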